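The left-handed substrate leaves faster than its mirror image, and the lead shrinks with heat. Both steps carry the same [partner] and [free catalyst], so these cancel from the ratio of the two rates. With r and l the fractions of right-handed and left-handed substrate left, the selectivity factor s follows from the readings:

s = ln l / ln r

excess = (r − l) / (2 − r − l)

| flask | left-handed substrate | right-handed substrate | partner | free catalyst | impurity | temperature | remark | time |
|---|---|---|---|---|---|---|---|---|
| Thursday's | 0.30 M | 0.30 M | 0.60 M | 42 mM | 10 mM | 8 °C | run made earlier |  |
| Saturday's | 0.30 M | 0.30 M | 0.60 M | 42 mM | 15 mM | 35 °C | run made earlier |  |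
| west | 0.30 M | 0.30 M | 0.600 M | 42 mM | 20 mM | 45 °C |  | 30 d |
| south-west | 0.30 M | 0.30 M | 0.600 M | 42 mM | 20 mM | 20 °C |  | 30 d |
| north-west | 0.30 M | 0.30 M | 0.600 M | 42 mM | 20 mM | −5 °C |  | 30 d |

| run | time / d | left-handed product / % | right-handed product / % | left-handed substrate / % |
|---|---|---|---|---|
| Thursday's | 30.0 | 47.3 | 28.9 | 3.1 |
| Thursday's | 60.0 | 49.1 | 34.3 | 1.4 |
| Thursday's | 100 | 49.2 | 38.2 | 1.6 |
| Thursday's | 120 | 50.5 | 38.7 | 0.1 |
| Thursday's | 150 | 50.0 | 39.4 | 0.7 |
| Thursday's | 200 | 49.5 | 41.0 | 0.3 |
| Saturday's | 3.00 | 39.3 | 30.6 | 10.5 |
| Saturday's | 10.0 | 46.8 | 42.0 | 3.2 |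
| Saturday's | 15.0 | 48.8 | 43.5 | 3.3 |
| Saturday's | 25.0 | 48.4 | 46.3 | 1.5 |
| Saturday's | 40.0 | 49.8 | 46.4 | 0.6 |
| Saturday's | 50.0 | 50.3 | 47.5 | 0.8 |

(readings scatter by 0.5 percentage points)

1. the flask with the highest excess of left-handed product over right-handed product ("all alike" if they lie within 1.5 percentage points) (west / south-west / north-west / all alike)
2. excess of left-handed product over right-handed product at the end, west
3. excess of left-handed product over right-handed product at the end, south-west
4. excess of left-handed product over right-handed product at the end, north-west

- free catalyst is single-handed; left-handed substrate and right-handed substrate are mirror images of each other, charged as a racemate, each of them at the stated concentration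
- reactions considered so far: partner + free catalyst + right-handed substrate -> free catalyst + right-handed product; partner + free catalyst + left-handed substrate -> free catalyst + left-handed product; free catalyst <-> dormant form; free catalyst + impurity -> spent catalyst
- an excess is below zero if the other one leads

Thursday's flask at 30.0 d has r = 0.414 and s = 3.15. Saturday's flask at 3.00 d has r = 0.392 and s = 1.67. Taking ln s as straight in 1/T, I get s = 4.49 for north-west, 2.34 for south-west and 1.35 for west.

The zero of the scale is full conversion, since 0.600 M of partner covers both substrates and r = l = 0 gives no excess. The top is the start, where r nears 1: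

ceiling = (s − 1) / (s + 1)

The ceiling is 63.5% for north-west, 40.1% for south-west and 15.0% for west, so north-west stands highest, and I commit to it.

North-west is colder than Thursday's flask and, taking impurity one for one, holds less active catalyst: 22.0 mM against 32.0 mM. So its r exceeds 0.414, and the floor is

excess ≥ 25.2%

Thursday's and Saturday's r nearly match, but their partner does not: 23.8% of its charge is left in Thursday's flask and 30.1% in Saturday's. Since ln r falls in step with the partner left, I weigh each ln r by the mean of the reciprocal partner fraction between start and reading, 2.60 for Thursday's and 2.16 for Saturday's. The rate per active catalyst, carried to −5 °C, then scales Thursday's ln r by 0.273. With the catalyst ratio as well, and [partner] staying higher in north-west, r stays below 0.848: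

excess ≤ 54.9%

The forecast names north-west, with 1.3% for west, 13% for south-west and 52% for north-west, the last inside my bracket, noting “Partner is exactly stoichiometric, so the tail is second order and slows”.

The flask gives north-west, with 0.972% for west, 13.8% for south-west and 45.1% for north-west.

    partner + free catalyst + right-handed substrate → free catalyst + right-handed product (k = 0.0110 M⁻² min⁻¹, Ea = 59.0 kJ mol⁻¹)
    partner + free catalyst + left-handed substrate → free catalyst + left-handed product (k = 0.0250 M⁻² min⁻¹, Ea = 40.0 kJ mol⁻¹)
    free catalyst ⇌ dormant form (K = 0.840, k = 2.00 × 10⁻⁴ min⁻¹, Ea = 108 kJ mol⁻¹, ΔH = −45.0 kJ mol⁻¹)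
    free catalyst + impurity → spent catalyst (k = 6.00 M⁻¹ min⁻¹, Ea = 54.0 kJ mol⁻¹)
    (constants at 20 °C)

North-west lies 18 percentage points under its ceiling, having converted 57.2%. Two things act together on this excess, the hour of the reading and the conversion of free catalyst with impurity: north-west reads 45.1%, falls to 18.7% at 300 d, and reads 36.0% at the asked time with the impurity step taken away. The neighbour of north-west with 0.050 M of impurity has 0% free catalyst and keeps 99.8% of its right-handed substrate. Held against my ceiling of 63.5%, that neighbour reads 64.8%.

The readings are simulated for an exercise, and the scatter is random.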